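**Plan**

- Retrosynthesis cuts, in this order: the ester C–O bond between the left acid and the CH2O group on C1 of ring B; the O–CH2 bond of the seven-membered lactone (ring C); the trisubstituted C=C bonds of both halves, back to aldehydes (Morita–Baylis–Hillman logic); and the two C–C bonds that hold the C2 and C3 carbons on ring B, back to a cyclobutane photoadduct of 4-isopropylcyclohexenone.
- Forward: ring B is made first (Michael/aldol), a cyclobutane is fused on and cut to the cis C2 acid/C3 aldehyde, the bromomethyl-enoate is built on C3, ring C is closed by O-alkylation, and the left acid (from the enantiomeric enone) is attached last, before global desilylation.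
- Enabling feature: in ring C the lactone oxygen is bound to an allylic CH2 that is cis to fusion carbon C3 across the ring alkene, and the acyl carbon sits on C2, cis to C3 on ring B. A (Z)-2-(bromomethyl)enoate on C3 therefore holds CH2Br next to the C2 carboxylate.
- Stereochemistry: C4 of each half comes from a prolinol-ether-catalysed Michael addition ((S)-enone for the right half, (R)-enone for the left). C2/C3 come from a cis [2+2] anti to isopropyl, and C1 from Grignard attack anti to the cyclobutane. The left C3 comes from cuprate addition trans to isopropyl, and both alkene geometries from thermodynamically controlled allylic transpositions.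

Key step: step 12

Notation: ring B is numbered C1 (carbinol carbon), C2 (lactone α-carbon), C3 (fusion carbon bearing the alkene), C4 (isopropyl carbon), C5, C6. The α face carries the C2 and C3 carbon substituents and the C1 oxygen; the β face carries the isopropyl group and the C1 CH2O group.

Remark: oxo acid 13 may rest as its cyclic hydroxy-lactone tautomer; it is assumed to react through the open-chain carboxylic acid.

**Route**

Step 1
Reactants: 1 isovaleraldehyde; 2 methyl vinyl ketone
Product: 4 (S)-4-isopropylcyclohex-2-en-1-one, via (S)-2-isopropyl-5-oxohexanal 3 (not isolated)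
Conditions: (S)-2-[methoxy(diphenyl)methyl]pyrrolidine (5 mol%), ethyl 3,4-dihydroxybenzoate (20 mol%), neat, 4 °C; then LiOH, i-PrOH, rt
Reagents that add atoms: none
Why: Enamine-catalysed Michael addition in which the (E)-enamine should be attacked on the face away from the diarylmethyl group, giving the (S)-centre (C4), followed by an intramolecular aldol condensation (Robinson-type annulation) that leaves it untouched.

Step 2
Reactants: 4 (S)-4-isopropylcyclohex-2-en-1-one; 5 allene
Product: 6 (1R,5S,6S)-5-isopropyl-8-methylenebicyclo[4.2.0]octan-2-one (cis-fused; cyclobutane on the α face)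
Conditions: hν (medium-pressure Hg lamp, Pyrex), excess 5, THF, −78 °C; then basic Al2O3, Et2O, rt
Reagents that add atoms: none
Why: Enone–allene [2+2] photocycloaddition through the enone triplet; the allene should add head-to-head (its sp2 carbon to C2) on the face opposite the C4 isopropyl group, which sets C3, and the four-membered ring persists only cis-fused (alumina epimerises any trans-fused adduct at C2), which sets C2.

Step 3
Reactants: 6 photoadduct ketone
Product: 8 diol (C1 α-OH and β-CH2OH on the methylenecyclobutane), via β-hydroxysilane 7 (not isolated)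
Conditions: (i-PrO)Me2SiCH2MgCl [from ClCH2SiMe2(O-i-Pr), Mg], THF, 0 °C; then KF, KHCO3, 30% H2O2, THF/MeOH, rt
Reagents that add atoms: (isopropoxydimethylsilyl)methylmagnesium chloride, CC(C)O[Si](C)(C)C[Mg]Cl; hydrogen peroxide, OO
Why: Nucleophilic hydroxymethylation (Grignard addition, then Tamao oxidation of C–Si to C–OH); the Grignard reagent should attack the ketone on the convex β face, anti to the cis-fused cyclobutane, so that CH2 ends cis to isopropyl and the tertiary oxygen cis to the C2/C3 substituents, which sets C1.

Step 4
Reactants: 8 diol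
Product: 9 acetonide (spiro-1,3-dioxolane at C1)
Conditions: 2,2-dimethoxypropane, pyridinium p-toluenesulfonate (cat.), acetone, rt
Reagents that add atoms: 2,2-dimethoxypropane, COC(C)(C)OC
Why: Acid-catalysed transketalisation masks both hydroxyls, which keeps the tertiary OH from forming a bridged lactol with the later C3 aldehyde; no stereocentre is involved.

Step 5
Reactants: 9 acetonide
Product: 10 cyclobutanone (C=O on the carbon bound to C2)
Conditions: O3, CH2Cl2, −78 °C; then Me2S, −78 °C to rt
Reagents that add atoms: ozone, [O-][O+]=O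
Why: Ozonolysis (Criegee mechanism) of the exocyclic 1,1-disubstituted alkene; the acetonide is inert and the ring fusion can only stay cis.

Step 6
Reactants: 10 cyclobutanone
Product: 13 cis oxo acid (C2 α-CO2H; C3 α-CHO; C1 acetonide), via trimethylsilyl enol ether 11 (not isolated), via trimethylsilyl ester 12 (not isolated)
Conditions: i-Pr2NLi, Me3SiCl (in situ), THF, −78 °C; then O3, CH2Cl2/MeOH, −78 °C; Me2S; aqueous work-up
Reagents that add atoms: ozone, [O-][O+]=O
Why: Kinetic deprotonation should occur at the cyclobutanone CH2 rather than at the hindered C2 methine, and ozonolysis of the silyl enol ether cuts that C=C so that C2 keeps the carboxyl carbon and C3 the formyl carbon, with the cis relationship from step 2 intact.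

Step 7
Reactants: 13 cis oxo acid
Product: 14 2-phenylpropan-2-yl (cumyl) ester of 13
Conditions: 2-phenylpropan-2-yl 2,2,2-trichloroacetimidate, CH2Cl2, rt
Reagents that add atoms: 2-phenylpropan-2-yl 2,2,2-trichloroacetimidate, CC(C)(OC(=N)C(Cl)(Cl)Cl)c1ccccc1
Why: Trichloroacetimidate O-alkylation, in which the acid protonates the imidate and the ion pair collapses to the ester; the tertiary ester is chosen because it should resist lactonisation by the carbinol of step 9 and later leaves with dilute acid.

Step 8
Reactants: 15 acryloyl chloride; 16 2-(trimethylsilyl)ethanol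
Product: 17 2-(trimethylsilyl)ethyl acrylate
Conditions: Et3N, CH2Cl2, 0 °C
Reagents that add atoms: none
Why: Schotten–Baumann-type acylation of a primary alcohol by an acid chloride.

Step 9
Reactants: 14 cumyl ester aldehyde; 17 2-(trimethylsilyl)ethyl acrylate
Product: 18 Morita–Baylis–Hillman carbinol on C3 (both carbinol epimers)
Conditions: DABCO (1 equiv), 17 (3 equiv), 1,4-dioxane/H2O (1:1), rt
Reagents that add atoms: none
Why: Morita–Baylis–Hillman reaction (amine conjugate addition, aldol addition, amine elimination); the new carbinol centre is not controlled and is erased in step 10, while C3 is the favoured equatorial epimer and should not drift under the amine.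

Step 10
Reactants: 18 carbinol
Product: 19 (Z)-2-(bromomethyl)enoate on C3 (cumyl ester at C2)
Conditions: NBS, Me2S, CH2Cl2, 0 °C to rt
Reagents that add atoms: N-bromosuccinimide, BrN1C(=O)CCC1=O
Why: Corey–Kim-type activation of the carbinol as an alkoxysulfonium ion and SN2′ delivery of bromide with allylic transposition; both epimers should converge on the (Z)-alkene, which places CH2Br cis to C3.

Step 11
Reactants: 19 bromo cumyl ester
Product: 20 bromo acid (free C2 carboxylic acid)
Conditions: CF3CO2H (2 vol%), CH2Cl2, 0 °C
Reagents that add atoms: none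
Why: Acid-catalysed E1 cleavage of the tertiary benzylic ester (loss of the cumyl cation as α-methylstyrene) should be far faster than cleavage of the acetonide or the silylethyl ester in dilute anhydrous acid.

Step 12
Reactants: 20 bromo acid
Product: 22 bicyclic lactone of rings B and C (acetonide; silylethyl ester), via caesium carboxylate 21 (not isolated)
Conditions: Cs2CO3, DMF (0.005 M, slow addition of 20), rt
Reagents that add atoms: none
Why: Cs2CO3 converts 20 into the caesium carboxylate 21, whose loosely paired oxygen displaces bromide from the primary allylic CH2 in an intramolecular SN2 reaction that forms the O–CH2 bond of the lactone. The closest known reaction type is caesium-carboxylate alkylation, as used to lactonise ω-halo acids and to esterify allylic bromides derived from Morita–Baylis–Hillman adducts. Ring C closes in the 7-exo-tet mode. No stereocentre is created, and C2 keeps its configuration because the carboxyl group is never turned into an acylating species and the carboxylate α-proton is not acidic towards carbonate. The step needs direct SN2 attack to beat conjugate SN2′ attack at the alkene CH (which would give a five-membered lactone) and intermolecular alkylation: the (Z)-geometry holds CH2Br on the same side of the alkene as C3 and hence next to the cis C2 carboxylate, the alkene CH is a hindered terminus, no nucleophilic amine or added halide is present to relay the bromide, and high dilution suppresses oligomers.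

Step 13
Reactants: 1 isovaleraldehyde; 2 methyl vinyl ketone
Product: 24 (R)-4-isopropylcyclohex-2-en-1-one, via (R)-2-isopropyl-5-oxohexanal 23 (not isolated)
Conditions: (R)-2-[methoxy(diphenyl)methyl]pyrrolidine (5 mol%), ethyl 3,4-dihydroxybenzoate (20 mol%), neat, 4 °C; then LiOH, i-PrOH, rt
Reagents that add atoms: none
Why: Same enamine Michael/aldol condensation as step 1 with the enantiomeric catalyst, which should give the (R)-centre that the left half requires.

Step 14
Reactants: 24 (R)-4-isopropylcyclohex-2-en-1-one
Product: 26 trans-4-isopropyl-3-vinylcyclohex-1-en-1-yl triflate, via bromomagnesium enolate 25 (not isolated)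
Conditions: CH2=CHMgBr, CuBr·SMe2 (10 mol%), THF, −78 °C; then N-(5-chloro-2-pyridyl)bis(trifluoromethanesulfonimide), −78 °C to rt
Reagents that add atoms: vinylmagnesium bromide, C=C[Mg]Br; N-(5-chloro-2-pyridyl)bis(trifluoromethanesulfonimide), O=S(=O)(N(c1ccc(Cl)cn1)S(=O)(=O)C(F)(F)F)C(F)(F)F
Why: Copper-catalysed conjugate addition should deliver vinyl to C3 trans to the adjacent isopropyl group, and O-triflation of the regiodefined enolate fixes the ring alkene between C1 and C2.

Step 15
Reactants: 26 vinyl enol triflate
Product: 27 trans-3-formyl-4-isopropylcyclohex-1-en-1-yl triflate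
Conditions: O3, CH2Cl2, −78 °C (Sudan Red 7B end point); then Me2S
Reagents that add atoms: ozone, [O-][O+]=O
Why: Chemoselective ozonolysis, because the monosubstituted vinyl group is far more electron-rich than the enol triflate C=C.

Step 16
Reactants: 27 aldehyde; 28 methyl propiolate
Product: 30 carbinol methyl 2-[hydroxy(ring)methyl]acrylate (both carbinol epimers), via α-aluminated acrylate 29 (not isolated)
Conditions: i-Bu2AlH, N-methylmorpholine N-oxide, THF, 0 °C, 28; then 27, 0 °C to rt
Reagents that add atoms: none
Why: Hydroalumination of the propiolate gives an α-aluminated acrylate that adds to the aldehyde (vinylalumination, an amine-free equivalent of the Morita–Baylis–Hillman reaction), which should avoid base-induced migration of the ring alkene; the carbinol centre is erased in step 17 and the ring centre is the favoured trans epimer.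

Step 17
Reactants: 30 carbinol
Product: 32 (E)-2-(acetoxymethyl)enoate (CH2OAc cis to the ring), via secondary allylic acetate 31 (not isolated)
Conditions: Ac2O, pyridine, DMAP (cat.), CH2Cl2, 0 °C to rt; then DABCO (0.3 equiv), THF, 65 °C
Reagents that add atoms: acetic anhydride, CC(=O)OC(C)=O
Why: O-Acetylation followed by DABCO-mediated SN2′–SN2′ allylic transposition of the acetate, which should settle on the more stable trisubstituted (E)-enoate.

Step 18
Reactants: 32 allylic acetate
Product: 33 (E)-2-(hydroxymethyl)enoate triflate
Conditions: K2CO3 (0.2 equiv), MeOH, 0 °C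
Reagents that add atoms: none
Why: Zemplén-type transesterification of the primary acetate; the methyl ester is degenerate towards methanol and the enol triflate should survive at 0 °C.

Step 19
Reactants: 33 enol triflate
Product: 34 diol methyl ester (ring CH2OH and side-chain CH2OH)
Conditions: Bu3SnCH2OH, Pd(PPh3)4 (5 mol%), LiCl, 1,4-dioxane, 100 °C
Reagents that add atoms: (tributylstannyl)methanol, OC[Sn](CCCC)(CCCC)CCCC
Why: Stille coupling (oxidative addition of zerovalent palladium to the enol triflate, transfer of hydroxymethyl from tin, reductive elimination) installs the ring CH2OH without touching the enoate.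

Step 20
Reactants: 34 diol
Product: 35 bis(tert-butyldimethylsilyl) ether methyl ester
Conditions: t-BuMe2SiCl, imidazole, DMF, rt
Reagents that add atoms: tert-butyldimethylsilyl chloride, CC(C)(C)[Si](C)(C)Cl
Why: Standard silylation of two primary allylic alcohols.

Step 21
Reactants: 35 methyl ester
Product: 36 left acid (both CH2OH groups as silyl ethers)
Conditions: LiOH, THF/MeOH/H2O, 40 °C; then 1 M HCl to pH 4
Reagents that add atoms: lithium hydroxide, [Li+].[OH-]
Why: Saponification (acyl-oxygen cleavage) of the methyl ester; the primary silyl ethers and the (E)-alkene should be stable to hydroxide.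

Step 22
Reactants: 22 bicyclic lactone acetonide
Product: 37 diol lactone (C1 tertiary OH and CH2OH free)
Conditions: AcOH/THF/H2O (3:1:1), 40 °C
Reagents that add atoms: none
Why: Acid-catalysed hydrolysis of the dioxolane; the lactone and the silylethyl ester should survive dilute acetic acid.

Step 23
Reactants: 37 diol lactone; 36 left acid
Product: 38 coupled ester (left acid on the C1 CH2O group; silyl ethers and silylethyl ester in place)
Conditions: DCC, DMAP (cat.), CH2Cl2, 0 °C to rt
Reagents that add atoms: none
Why: Steglich esterification, in which the primary hydroxyl is acylated and the tertiary one is not; any minor diastereomer from incomplete enantiopurity of the two halves is removed here.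

Step 24
Reactants: 38 coupled ester
Product: 39 target compound
Conditions: (Me2N)3S+ Me3SiF2− (excess), DMF, 0 °C to rt; aqueous NH4Cl
Reagents that add atoms: none
Why: Fluoride cleaves both silyl ethers and fragments the 2-(trimethylsilyl)ethyl ester (β-elimination to ethylene and carboxylate) under essentially non-basic conditions that should spare the lactone, the ester link and the allylic alcohols.

**Compound list**

1 | isovaleraldehyde | CC(C)CC=O | starting material
2 | methyl vinyl ketone | CC(=O)C=C | starting material
3 | (S)-2-isopropyl-5-oxohexanal | CC(C)[C@@H](C=O)CCC(C)=O | intermediate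
4 | (S)-4-isopropylcyclohex-2-en-1-one | CC(C)[C@@H]1CCC(=O)C=C1 | intermediate
5 | allene (propadiene) | C=C=C | starting material
6 | (1R,5S,6S)-5-isopropyl-8-methylenebicyclo[4.2.0]octan-2-one | O=C1CC[C@@H](C(C)C)[C@@H]2CC(=C)[C@@H]21 | intermediate
7 | β-hydroxysilane: C1 α-OH, β-CH2SiMe2(O-i-Pr) adduct of 6 | CC(C)O[Si](C)(C)C[C@@]1(O)CC[C@@H](C(C)C)[C@@H]2CC(=C)[C@@H]21 | intermediate
8 | diol: C1 α-OH, β-CH2OH, methylenecyclobutane intact | OC[C@@]1(O)CC[C@@H](C(C)C)[C@@H]2CC(=C)[C@@H]21 | intermediate
9 | acetonide of 8 | CC1(C)OC[C@@]2(O1)CC[C@@H](C(C)C)[C@@H]3CC(=C)[C@@H]32 | intermediate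
10 | cyclobutanone (C=O on the carbon bound to C2) | CC1(C)OC[C@@]2(O1)CC[C@@H](C(C)C)[C@@H]3CC(=O)[C@@H]32 | intermediate
11 | trimethylsilyl enol ether of 10 (C=C towards the CH bound to C3) | CC1(C)OC[C@@]2(O1)CC[C@@H](C(C)C)[C@@H]3C=C(O[Si](C)(C)C)[C@@H]32 | intermediate
12 | trimethylsilyl ester of 13 | CC1(C)OC[C@@]2(O1)CC[C@@H](C(C)C)[C@H](C=O)[C@@H]2C(=O)O[Si](C)(C)C | intermediate
13 | cis oxo acid: C2 α-CO2H, C3 α-CHO, C4 β-isopropyl, C1 acetonide | CC1(C)OC[C@@]2(O1)CC[C@@H](C(C)C)[C@H](C=O)[C@@H]2C(=O)O | intermediate
14 | cumyl ester of 13 | CC1(C)OC[C@@]2(O1)CC[C@@H](C(C)C)[C@H](C=O)[C@@H]2C(=O)OC(C)(C)c1ccccc1 | intermediate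
15 | acryloyl chloride | C=CC(=O)Cl | starting material
16 | 2-(trimethylsilyl)ethanol | OCC[Si](C)(C)C | starting material
17 | 2-(trimethylsilyl)ethyl acrylate | C=CC(=O)OCC[Si](C)(C)C | intermediate
18 | Morita–Baylis–Hillman carbinol on C3, cumyl ester at C2 (carbinol epimers) | CC1(C)OC[C@@]2(O1)CC[C@@H](C(C)C)[C@H](C(O)C(=C)C(=O)OCC[Si](C)(C)C)[C@@H]2C(=O)OC(C)(C)c1ccccc1 | intermediate
19 | (Z)-2-(bromomethyl)enoate on C3, cumyl ester at C2 | CC1(C)OC[C@@]2(O1)CC[C@@H](C(C)C)[C@H](/C=C(\CBr)C(=O)OCC[Si](C)(C)C)[C@@H]2C(=O)OC(C)(C)c1ccccc1 | intermediate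
20 | cis bromo acid (key-step precursor) | CC1(C)OC[C@@]2(O1)CC[C@@H](C(C)C)[C@H](/C=C(\CBr)C(=O)OCC[Si](C)(C)C)[C@@H]2C(=O)O | intermediate
21 | caesium carboxylate of 20 | CC1(C)OC[C@@]2(O1)CC[C@@H](C(C)C)[C@H](/C=C(\CBr)C(=O)OCC[Si](C)(C)C)[C@@H]2C(=O)[O-].[Cs+] | intermediate
22 | bicyclic lactone of rings B and C, acetonide, silylethyl ester | CC1(C)OC[C@@]2(O1)CC[C@@H](C(C)C)[C@@H]3C=C(C(=O)OCC[Si](C)(C)C)COC(=O)[C@@H]32 | intermediate
23 | (R)-2-isopropyl-5-oxohexanal | CC(C)[C@H](C=O)CCC(C)=O | intermediate
24 | (R)-4-isopropylcyclohex-2-en-1-one | CC(C)[C@H]1CCC(=O)C=C1 | intermediate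
25 | bromomagnesium enolate of trans-3-vinyl-4-isopropylcyclohexanone | CC(C)[C@H]1CCC(O[Mg]Br)=C[C@@H]1C=C | intermediate
26 | trans-4-isopropyl-3-vinylcyclohex-1-en-1-yl triflate | CC(C)[C@H]1CCC(OS(=O)(=O)C(F)(F)F)=C[C@@H]1C=C | intermediate
27 | trans-3-formyl-4-isopropylcyclohex-1-en-1-yl triflate | CC(C)[C@H]1CCC(OS(=O)(=O)C(F)(F)F)=C[C@@H]1C=O | intermediate
28 | methyl propiolate | C#CC(=O)OC | starting material
29 | [1-(methoxycarbonyl)vinyl]diisobutylaluminium | C=C(C(=O)OC)[Al](CC(C)C)CC(C)C | intermediate
30 | left carbinol: methyl 2-[hydroxy(ring)methyl]acrylate, ring as in 27 (carbinol epimers) | CC(C)[C@H]1CCC(OS(=O)(=O)C(F)(F)F)=C[C@@H]1C(O)C(=C)C(=O)OC | intermediate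
31 | secondary allylic acetate of 30 | CC(C)[C@H]1CCC(OS(=O)(=O)C(F)(F)F)=C[C@@H]1C(OC(C)=O)C(=C)C(=O)OC | intermediate
32 | (E)-2-(acetoxymethyl)enoate, enol triflate | CC(C)[C@H]1CCC(OS(=O)(=O)C(F)(F)F)=C[C@@H]1/C=C(\COC(C)=O)C(=O)OC | intermediate
33 | (E)-2-(hydroxymethyl)enoate, enol triflate | CC(C)[C@H]1CCC(OS(=O)(=O)C(F)(F)F)=C[C@@H]1/C=C(\CO)C(=O)OC | intermediate
34 | left diol methyl ester | CC(C)[C@H]1CCC(CO)=C[C@@H]1/C=C(\CO)C(=O)OC | intermediate
35 | left bis(silyl ether) methyl ester | CC(C)[C@H]1CCC(CO[Si](C)(C)C(C)(C)C)=C[C@@H]1/C=C(\CO[Si](C)(C)C(C)(C)C)C(=O)OC | intermediate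
36 | left acid, bis(silyl ether) | CC(C)[C@H]1CCC(CO[Si](C)(C)C(C)(C)C)=C[C@@H]1/C=C(\CO[Si](C)(C)C(C)(C)C)C(=O)O | intermediate
37 | diol lactone (rings B and C), silylethyl ester | OC[C@@]1(O)CC[C@@H](C(C)C)[C@@H]2C=C(C(=O)OCC[Si](C)(C)C)COC(=O)[C@@H]21 | intermediate
38 | coupled ester, fully protected | CC(C)[C@H]1CCC(CO[Si](C)(C)C(C)(C)C)=C[C@@H]1/C=C(\CO[Si](C)(C)C(C)(C)C)C(=O)OC[C@@]1(O)CC[C@@H](C(C)C)[C@@H]2C=C(C(=O)OCC[Si](C)(C)C)COC(=O)[C@@H]21 | intermediate
39 | CNP0361406.3 | CC(C)[C@H]1CCC(CO)=C[C@@H]1/C=C(\CO)C(=O)OC[C@@]1(O)CC[C@@H](C(C)C)[C@@H]2C=C(C(=O)O)COC(=O)[C@@H]21 | target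

**Counts and risks**

Total steps: 24. Longest linear sequence: 14 steps (steps 1–7, 9–12, 22–24).

Most likely to fail, riskiest first:

1. Step 9. The amine-catalysed aldol stage may be too slow at the doubly flanked C3 aldehyde, so that hydrolysis and oligomerisation of the acrylate outrun product formation. Fallback: deliver the acrylate α-carbon as a preformed organoaluminium nucleophile. Propiolic acid is esterified with 16 (DCC, DMAP cat.) to 2-(trimethylsilyl)ethyl propiolate F1. Hydroalumination with i-Bu2AlH and N-methylmorpholine N-oxide gives the α-aluminated acrylate F2, which is added to aldehyde 14 at 0 °C to give carbinol 18, where the route resumes.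

2. Step 12. Conjugate SN2′ closure to the five-membered lactone, or intermolecular alkylation to oligomers, may compete with the 7-exo-tet displacement. Fallback: close ring C at the acyl C–O bond instead. Bromide 19 is displaced with HCO2Na in DMF to give the allylic formate F3. Dilute CF3CO2H removes the cumyl ester to give formate acid F4, and KHCO3 in MeOH frees the allylic alcohol to give seco hydroxy acid F5. Shiina lactonisation of F5 (2-methyl-6-nitrobenzoic anhydride, DMAP, high dilution) gives lactone 22.

3. Step 23. Acylation of the neopentyl-type primary hydroxyl by the α-substituted acrylic acid may be slow enough for the lactone acyl group to migrate onto that hydroxyl (ring contraction), or for N-acylurea formation to consume the acid. Fallback: join the halves by carboxylate alkylation. Diol 37 is tosylated at the primary hydroxyl (TsCl, pyridine, 0 °C) to the primary tosylate F6. With acid 36 and Cs2CO3 in DMF at 50 °C, the tertiary alkoxide closes onto CH2OTs to give the spiro-epoxide F7, which the caesium carboxylate of 36 opens at its CH2 terminus to give coupled ester 38.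

Further compounds
F1 | step 9 | 2-(trimethylsilyl)ethyl propiolate | C#CC(=O)OCC[Si](C)(C)C
F2 | step 9 | [1-((2-(trimethylsilyl)ethoxy)carbonyl)vinyl]diisobutylaluminium | C=C(C(=O)OCC[Si](C)(C)C)[Al](CC(C)C)CC(C)C
F3 | step 12 | (E)-2-(formyloxymethyl)enoate on C3, cumyl ester at C2 | CC1(C)OC[C@@]2(O1)CC[C@@H](C(C)C)[C@H](/C=C(\COC=O)C(=O)OCC[Si](C)(C)C)[C@@H]2C(=O)OC(C)(C)c1ccccc1
F4 | step 12 | formate acid (free C2 carboxylic acid) | CC1(C)OC[C@@]2(O1)CC[C@@H](C(C)C)[C@H](/C=C(\COC=O)C(=O)OCC[Si](C)(C)C)[C@@H]2C(=O)O
F5 | step 12 | seco hydroxy acid | CC1(C)OC[C@@]2(O1)CC[C@@H](C(C)C)[C@H](/C=C(\CO)C(=O)OCC[Si](C)(C)C)[C@@H]2C(=O)O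
F6 | step 23 | primary tosylate of diol lactone 37 | Cc1ccc(cc1)S(=O)(=O)OC[C@@]1(O)CC[C@@H](C(C)C)[C@@H]2C=C(C(=O)OCC[Si](C)(C)C)COC(=O)[C@@H]21
F7 | step 23 | C1 spiro-epoxide of the bicyclic lactone | C1O[C@@]12CC[C@@H](C(C)C)[C@@H]3C=C(C(=O)OCC[Si](C)(C)C)COC(=O)[C@@H]32
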